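The target is a cyclohexene (ring carbons C1–C6): C1 carries CH2OBz and the epoxide oxygen it shares with C6, C2 bears OMe, C3 bears OBz, and C4=C5 is the alkene. Stripped of its C2, C3 and C6 oxygens, the ring is a cyclohexa-2,5-dien-1-ol bisected by a mirror plane containing C1 and C4, so the C2=C3 and C5=C6 alkenes are enantiotopic. A chiral hafnium bishydroxamate epoxidises one of them on the hydroxyl face and fixes C1, C2 and C3 in one operation. The precursor is achiral (1-hydroxycyclohexa-2,5-dien-1-yl)methyl benzoate, made from 1,4-dihydrobenzoic acid. Benzoate opening, methylation and an anti epoxide transposition at C5/C6 complete the route.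

Key step: step 5

Conventions and assumption: the locants C1–C6 defined above are kept in all names (they are not lowest-locant numbers). β is the face of the C1 oxygen and α the face of the C1 CH2O group; seen from the β face, C1→C2→C3 runs clockwise. The ligand enantiomer that selects the C2=C3 alkene is assumed to be (R,R); should the catalyst prefer the other alkene, the (S,S) ligand is used.

Step 1
Reactants: 1 cyclohexa-2,5-diene-1-carboxylic acid; 2 (trimethylsilyl)diazomethane
Product: 3 methyl cyclohexa-2,5-diene-1-carboxylate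
Conditions: TMSCHN2 (2 M in hexanes), PhMe/MeOH 4:1, 0 °C to rt
Reagents that add atoms: (trimethylsilyl)diazomethane, C[Si](C)(C)C=[N+]=[N-]
Why: Diazoalkane O-methylation of a carboxylic acid runs under neutral conditions, so the skipped diene should neither move into conjugation nor aromatise; no stereocentre is formed.

Step 2
Reactants: 3 methyl cyclohexa-2,5-diene-1-carboxylate; 4 3-phenyl-2-(phenylsulfonyl)oxaziridine
Product: 6 methyl 1-hydroxycyclohexa-2,5-diene-1-carboxylate, via potassium enolate 5 (not isolated)
Conditions: KN(SiMe3)2, THF, −78 °C; then 4, −78 °C; aq NH4Cl quench at −78 °C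
Reagents that add atoms: 3-phenyl-2-(phenylsulfonyl)oxaziridine, O=S(=O)(c1ccccc1)N1OC1c1ccccc1
Why: Davis oxidation, in which the doubly allylic ester α-proton is removed and the enolate attacks the electrophilic oxaziridine oxygen through C1, the same position at which this enolate is alkylated; the product is achiral.

Step 3
Reactants: 6 methyl 1-hydroxycyclohexa-2,5-diene-1-carboxylate
Product: 7 1-(hydroxymethyl)cyclohexa-2,5-dien-1-ol
Conditions: LiAlH4, Et2O, 0 °C; aq potassium sodium tartrate work-up
Reagents that add atoms: none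
Why: Hydride reduction of an ester to the primary alcohol leaves isolated alkenes alone, and the non-acidic work-up protects the acid-labile doubly allylic carbinol; no stereocentre is formed.

Step 4
Reactants: 7 1-(hydroxymethyl)cyclohexa-2,5-dien-1-ol; 8 benzoyl chloride
Product: 9 (1-hydroxycyclohexa-2,5-dien-1-yl)methyl benzoate
Conditions: BzCl (1.05 equiv), pyridine, CH2Cl2, −20 to 0 °C
Reagents that add atoms: benzoyl chloride, O=C(Cl)c1ccccc1
Why: Acylation should pick the unhindered primary hydroxyl over the tertiary one on steric grounds; it installs the target's own primary ester and caps a hydroxyl that would otherwise direct the oxidant to the opposite ring face in step 5.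

Step 5
Reactants: 9 (1-hydroxycyclohexa-2,5-dien-1-yl)methyl benzoate; 10 cumene hydroperoxide
Product: 11 [(1S,2S,3S)-2,3-epoxy-1-hydroxycyclohex-5-en-1-yl]methyl benzoate (1β-OH; 2β,3β-epoxide)
Conditions: Hf(OtBu)4 (10 mol %), (R,R)-N,N'-dihydroxy-N,N'-bis(3,3,3-triphenylpropanoyl)cyclohexane-1,2-diamine (12 mol %), cumene hydroperoxide (1.2 equiv), DMPU, 4 Å MS, PhMe, 0 °C
Reagents that add atoms: cumene hydroperoxide, CC(C)(OO)c1ccccc1
Why: Exchange of tert-butoxide places the C1 alkoxide of 9 and the cumyl peroxide on the chiral tetravalent hafnium bishydroxamate, and the activated peroxide oxygen is passed within this complex to the alkene that the ligand pocket presents; the closest known reactions are the hydroxyl-directed asymmetric epoxidation of tertiary allylic alcohols by bishydroxamate complexes of tetravalent hafnium or zirconium and the titanium tartrate desymmetrisation of divinyl carbinols. The oxirane closes by concerted syn oxygen-atom transfer to the C2=C3 π bond, with both C–O bonds made in one event and not by a stepwise displacement. C2 and C3 are set cis to each other by that concertedness and on the β face by the C1–O–Hf tether, while C1 becomes stereogenic through the ligand's choice between the two enantiotopic alkenes. The step needs enantiotopic-group selectivity, syn facial selectivity and a stop after one epoxidation: the mirror symmetry of 9 leaves the ligand as the only differentiating element, the tertiary hydroxyl is the only free donor, and the oxidant is kept near one equivalent. A second epoxidation should preferentially consume the minor enantiomer, whose remaining alkene is the one the catalyst favours, so the enantiomeric purity of 11 is expected to rise with conversion.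

Step 6
Reactants: 11 [(1S,2S,3S)-2,3-epoxy-1-hydroxycyclohex-5-en-1-yl]methyl benzoate; 12 benzoic acid
Product: 13 [(1S,2S,3R)-3-(benzoyloxy)-1,2-dihydroxycyclohex-5-en-1-yl]methyl benzoate (1β-OH, 2β-OH, 3α-OBz)
Conditions: Ti(OiPr)4 (1.5 equiv), PhCO2H (2 equiv), CH2Cl2, rt; aq tartaric acid work-up
Reagents that add atoms: benzoic acid, OC(=O)c1ccccc1
Why: Ti(OiPr)4-mediated regioselective opening of a 2,3-epoxy alcohol, in which titanium bridges the C1 alkoxide and the syn epoxide oxygen and benzoate attacks C3, the carbon remote from the quaternary centre, by SN2 with inversion, setting the 3α-benzoate trans to the retained 2β-oxygen.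

Step 7
Reactants: 13 [(1S,2S,3R)-3-(benzoyloxy)-1,2-dihydroxycyclohex-5-en-1-yl]methyl benzoate; 14 trimethyloxonium tetrafluoroborate
Product: 15 [(1S,2S,3R)-3-(benzoyloxy)-1-hydroxy-2-methoxycyclohex-5-en-1-yl]methyl benzoate
Conditions: Me3OBF4, 1,8-bis(dimethylamino)naphthalene, 4 Å MS, CH2Cl2, 0 °C to rt
Reagents that add atoms: trimethyloxonium tetrafluoroborate, C[O+](C)C.F[B-](F)(F)F
Why: O-Alkylation with an oxonium salt under a hindered, non-nucleophilic base should methylate the secondary C2 hydroxyl in preference to the crowded tertiary C1 hydroxyl and avoids alkoxide conditions that would let the benzoates migrate; no stereocentre is touched.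

Step 8
Reactants: 15 [(1S,2S,3R)-3-(benzoyloxy)-1-hydroxy-2-methoxycyclohex-5-en-1-yl]methyl benzoate; 16 triethylsilyl trifluoromethanesulfonate
Product: 17 [(1S,2S,3R)-3-(benzoyloxy)-2-methoxy-1-(triethylsilyloxy)cyclohex-5-en-1-yl]methyl benzoate
Conditions: TESOTf, 2,6-lutidine, CH2Cl2, −78 to 0 °C
Reagents that add atoms: triethylsilyl trifluoromethanesulfonate, CC[Si](CC)(CC)OS(=O)(=O)C(F)(F)F
Why: Silyl triflates silylate hindered tertiary alcohols, and the ether removes the hydrogen-bond donor that would steer a peracid to the β face while adding bulk there; no stereocentre changes.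

Step 9
Reactants: 17 [(1S,2S,3R)-3-(benzoyloxy)-2-methoxy-1-(triethylsilyloxy)cyclohex-5-en-1-yl]methyl benzoate; 18 3-chloroperoxybenzoic acid
Product: 19 [(1S,2S,3R,5S,6S)-3-(benzoyloxy)-5,6-epoxy-2-methoxy-1-(triethylsilyloxy)cyclohexyl]methyl benzoate (5α,6α-epoxide)
Conditions: mCPBA, NaHCO3, CH2Cl2, 0 °C to rt
Reagents that add atoms: 3-chloroperoxybenzoic acid, OOC(=O)c1cccc(Cl)c1
Why: Prilezhaev epoxidation; in the half-chair with 2β-OMe and 3α-OBz equatorial the C1 silyloxy group is pseudoaxial on the β face and the α face shows only hydrogens, so the peracid should add from the α face and set C5 and C6 anti to the C1 oxygen.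

Step 10
Reactants: 19 [(1S,2S,3R,5S,6S)-3-(benzoyloxy)-5,6-epoxy-2-methoxy-1-(triethylsilyloxy)cyclohexyl]methyl benzoate; 20 diphenyl diselenide
Product: 23 [(1R,2S,3R,6S)-3-(benzoyloxy)-6-hydroxy-2-methoxy-1-(triethylsilyloxy)cyclohex-4-en-1-yl]methyl benzoate, via hydroxy selenide 21 (not isolated), via selenoxide 22 (not isolated)
Conditions: (PhSe)2, NaBH4, EtOH, rt to 40 °C; then THF, pyridine, 30% H2O2, 0 °C to rt
Reagents that add atoms: none
Why: Selenide-based transposition of an epoxide to an allylic alcohol, in which the borate-bound selenolate opens the oxirane at C5, away from the quaternary C1, with inversion (trans-diaxial, Fürst–Plattner), and the selenoxide then undergoes syn elimination with a C4 hydrogen away from the carbinol carbon, so C6 keeps its α-hydroxyl and the alkene appears at C4=C5.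

Step 11
Reactants: 23 [(1R,2S,3R,6S)-3-(benzoyloxy)-6-hydroxy-2-methoxy-1-(triethylsilyloxy)cyclohex-4-en-1-yl]methyl benzoate; 24 methanesulfonic anhydride
Product: 25 [(1S,2S,3R,6S)-3-(benzoyloxy)-6-(methanesulfonyloxy)-2-methoxy-1-(triethylsilyloxy)cyclohex-4-en-1-yl]methyl benzoate
Conditions: Ms2O, Et3N, CH2Cl2, −20 to 0 °C; used crude
Reagents that add atoms: methanesulfonic anhydride, CS(=O)(=O)OS(C)(=O)=O
Why: O-Sulfonylation of the only free hydroxyl goes with retention at C6 and turns the α-oxygen into a leaving group anti to the C1 oxygen, and the anhydride keeps chloride away from the allylic sulfonate.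

Step 12
Reactants: 25 [(1S,2S,3R,6S)-3-(benzoyloxy)-6-(methanesulfonyloxy)-2-methoxy-1-(triethylsilyloxy)cyclohex-4-en-1-yl]methyl benzoate
Product: 27 [(1R,2S,3R,6R)-3-(benzoyloxy)-1,6-epoxy-2-methoxycyclohex-4-en-1-yl]methyl benzoate (target CNP0231490.2), via tertiary alkoxide 26 (not isolated)
Conditions: Bu4NF, THF, 0 °C
Reagents that add atoms: none
Why: Fluoride cleaves the silyl ether and the freed C1 alkoxide displaces the anti C6 mesylate in an intramolecular Williamson reaction (3-exo-tet) with inversion at C6, which places the epoxide on the β face, cis to 2β-OMe and trans to 3α-OBz.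

Compound list

1 | cyclohexa-2,5-diene-1-carboxylic acid | OC(=O)C1C=CCC=C1 | starting material
2 | (trimethylsilyl)diazomethane | C[Si](C)(C)C=[N+]=[N-] | starting material
3 | methyl cyclohexa-2,5-diene-1-carboxylate | COC(=O)C1C=CCC=C1 | intermediate
4 | 3-phenyl-2-(phenylsulfonyl)oxaziridine (racemic) | O=S(=O)(c1ccccc1)N1OC1c1ccccc1 | starting material
5 | potassium enolate of 3 (formed in the flask) | COC([O-])=C1C=CCC=C1.[K+] | intermediate
6 | methyl 1-hydroxycyclohexa-2,5-diene-1-carboxylate | COC(=O)C1(O)C=CCC=C1 | intermediate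
7 | 1-(hydroxymethyl)cyclohexa-2,5-dien-1-ol | OCC1(O)C=CCC=C1 | intermediate
8 | benzoyl chloride | O=C(Cl)c1ccccc1 | starting material
9 | (1-hydroxycyclohexa-2,5-dien-1-yl)methyl benzoate (achiral; mirror plane through C1 and C4) | OC1(COC(=O)c2ccccc2)C=CCC=C1 | intermediate
10 | cumene hydroperoxide | CC(C)(OO)c1ccccc1 | starting material
11 | [(1S,2S,3S)-2,3-epoxy-1-hydroxycyclohex-5-en-1-yl]methyl benzoate (1β-OH; 2β,3β-epoxide) | O[C@]1(COC(=O)c2ccccc2)C=CC[C@@H]2O[C@H]12 | intermediate
12 | benzoic acid | OC(=O)c1ccccc1 | starting material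
13 | [(1S,2S,3R)-3-(benzoyloxy)-1,2-dihydroxycyclohex-5-en-1-yl]methyl benzoate (1β-OH, 2β-OH, 3α-OBz) | O[C@]1(COC(=O)c2ccccc2)C=CC[C@@H](OC(=O)c2ccccc2)[C@@H]1O | intermediate
14 | trimethyloxonium tetrafluoroborate | C[O+](C)C.F[B-](F)(F)F | starting material
15 | [(1S,2S,3R)-3-(benzoyloxy)-1-hydroxy-2-methoxycyclohex-5-en-1-yl]methyl benzoate (1β-OH, 2β-OMe, 3α-OBz) | O[C@]1(COC(=O)c2ccccc2)C=CC[C@@H](OC(=O)c2ccccc2)[C@@H]1OC | intermediate
16 | triethylsilyl trifluoromethanesulfonate | CC[Si](CC)(CC)OS(=O)(=O)C(F)(F)F | starting material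
17 | [(1S,2S,3R)-3-(benzoyloxy)-2-methoxy-1-(triethylsilyloxy)cyclohex-5-en-1-yl]methyl benzoate (1β-OSiEt3, 2β-OMe, 3α-OBz) | CC[Si](CC)(CC)O[C@]1(COC(=O)c2ccccc2)C=CC[C@@H](OC(=O)c2ccccc2)[C@@H]1OC | intermediate
18 | 3-chloroperoxybenzoic acid | OOC(=O)c1cccc(Cl)c1 | starting material
19 | [(1S,2S,3R,5S,6S)-3-(benzoyloxy)-5,6-epoxy-2-methoxy-1-(triethylsilyloxy)cyclohexyl]methyl benzoate (5α,6α-epoxide, anti to the C1 oxygen) | CC[Si](CC)(CC)O[C@]1(COC(=O)c2ccccc2)[C@H]2O[C@H]2C[C@@H](OC(=O)c2ccccc2)[C@@H]1OC | intermediate
20 | diphenyl diselenide | c1ccc(cc1)[Se][Se]c1ccccc1 | starting material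
21 | [3α-(benzoyloxy)-6α-hydroxy-2β-methoxy-5β-(phenylselanyl)-1β-(triethylsilyloxy)cyclohexyl]methyl benzoate (formed in the flask) | CC[Si](CC)(CC)O[C@]1(COC(=O)c2ccccc2)[C@@H](O)[C@H]([Se]c2ccccc2)C[C@@H](OC(=O)c2ccccc2)[C@@H]1OC | intermediate
22 | selenoxide of 21, configuration at selenium undefined (formed in the flask) | CC[Si](CC)(CC)O[C@]1(COC(=O)c2ccccc2)[C@@H](O)[C@H]([Se](=O)c2ccccc2)C[C@@H](OC(=O)c2ccccc2)[C@@H]1OC | intermediate
23 | [(1R,2S,3R,6S)-3-(benzoyloxy)-6-hydroxy-2-methoxy-1-(triethylsilyloxy)cyclohex-4-en-1-yl]methyl benzoate (6α-OH) | CC[Si](CC)(CC)O[C@]1(COC(=O)c2ccccc2)[C@@H](O)C=C[C@@H](OC(=O)c2ccccc2)[C@@H]1OC | intermediate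
24 | methanesulfonic anhydride | CS(=O)(=O)OS(C)(=O)=O | starting material
25 | [(1S,2S,3R,6S)-3-(benzoyloxy)-6-(methanesulfonyloxy)-2-methoxy-1-(triethylsilyloxy)cyclohex-4-en-1-yl]methyl benzoate (6α-OMs) | CC[Si](CC)(CC)O[C@]1(COC(=O)c2ccccc2)[C@@H](OS(C)(=O)=O)C=C[C@@H](OC(=O)c2ccccc2)[C@@H]1OC | intermediate
26 | tetrabutylammonium C1 alkoxide from 25 (formed in the flask) | [O-][C@]1(COC(=O)c2ccccc2)[C@@H](OS(C)(=O)=O)C=C[C@@H](OC(=O)c2ccccc2)[C@@H]1OC.CCCC[N+](CCCC)(CCCC)CCCC | intermediate
27 | [(1R,2S,3R,6R)-3-(benzoyloxy)-1,6-epoxy-2-methoxycyclohex-4-en-1-yl]methyl benzoate (1β,6β-epoxide, 2β-OMe, 3α-OBz) | CO[C@H]1[C@H](OC(=O)c2ccccc2)C=C[C@H]2O[C@]21COC(=O)c1ccccc1 | target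

Total step count: 12. Longest linear sequence: 12 steps (1 to 27).

Steps most likely to fail

Step 5. The catalyst may discriminate the two enantiotopic alkenes poorly, a second epoxidation may overrun, or the Lewis-acidic metal may trigger dehydrative aromatisation of the doubly allylic carbinol. The fallback gives up asymmetric catalysis for resolution. Setting out from 9, VO(acac)2 (catalytic) and tBuOOH in PhMe at 0 °C effect an alkoxide-directed syn epoxidation without a chiral ligand. This should give the racemate, that is 11 together with its mirror image ent-11 F1. The enantiomers are separated by preparative supercritical-fluid chromatography on an amylose tris(3,5-dimethylphenylcarbamate) phase, and the route is rejoined at 11.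

Step 9. The peracid may attack the β face in part, or the hindered, electron-poor alkene may react too slowly. The fallback replaces steps 9 and 10 by a Schenck ene reaction. Setting out from 17, photo-oxygenation (O2, tetraphenylporphyrin, visible light, CH2Cl2, 0 °C) should bring singlet oxygen to C6 on the open α face while the pseudoaxial α-hydrogen at C4 is transferred. C4 is the only allylic position with hydrogens, because C1 is quaternary. This gives [3α-(benzoyloxy)-6α-hydroperoxy-2β-methoxy-1β-(triethylsilyloxy)cyclohex-4-en-1-yl]methyl benzoate F2 with the alkene already at C4=C5. PPh3 reduces the hydroperoxide, and the route is rejoined at 23.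

Step 10. Opening of the crowded epoxide by selenolate may be slow enough for ethanolysis or migration of a benzoate to compete, and perseleninic acid may over-oxidise the new alkene. The fallback avoids selenium and protic base. Setting out from 19, TMSOTf and 2,6-lutidine followed by DBU in PhMe (0 °C to rt) should isomerise the silylated oxirane to an allylic silyl ether. The C5–O bond breaks and the anti C4 hydrogen is lost, while C1 offers no hydrogen for the other mode. This gives [3α-(benzoyloxy)-2β-methoxy-1β-(triethylsilyloxy)-6α-(trimethylsilyloxy)cyclohex-4-en-1-yl]methyl benzoate F3. Citric acid in MeOH at 0 °C removes the secondary trimethylsilyl group while the tertiary triethylsilyl ether stays, and the route is rejoined at 23.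

Further compounds

F1 | step 5 | ent-11, [(1R,2R,3R)-2,3-epoxy-1-hydroxycyclohex-5-en-1-yl]methyl benzoate | O[C@@]1(COC(=O)c2ccccc2)C=CC[C@H]2O[C@@H]12
F2 | step 9 | [3α-(benzoyloxy)-6α-hydroperoxy-2β-methoxy-1β-(triethylsilyloxy)cyclohex-4-en-1-yl]methyl benzoate | CC[Si](CC)(CC)O[C@]1(COC(=O)c2ccccc2)[C@@H](OO)C=C[C@@H](OC(=O)c2ccccc2)[C@@H]1OC
F3 | step 10 | [3α-(benzoyloxy)-2β-methoxy-1β-(triethylsilyloxy)-6α-(trimethylsilyloxy)cyclohex-4-en-1-yl]methyl benzoate | CC[Si](CC)(CC)O[C@]1(COC(=O)c2ccccc2)[C@@H](O[Si](C)(C)C)C=C[C@@H](OC(=O)c2ccccc2)[C@@H]1OC
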